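**Strategy.** The cyclohexene ring is disconnected at the C1–C6 bond by a retro-Claisen reading: the quaternary carbinol carbon C1 and its CH2OBz carbon are the α-carbon and carbonyl of a γ,δ-unsaturated aldehyde whose β-carbon is C6 and whose alkene is C4=C5. The precursor is therefore a pyran, not a carbocycle: a D-ribonolactone-derived 5-benzoyloxy-3,4-dihydro-2H-pyran carrying an (E)-2-(4-methoxybenzyloxy)vinyl group at C2, beside the ring oxygen. One thermal [3,3] shift expels that oxygen as the formyl group, closes the six-membered carbocycle, and sets the quaternary C1, the C6 carbinol and the C4=C5 alkene, while C2 and C3 come from D-ribose. Reduction then lets the benzoyl group migrate onto the new CH2OH.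

Key step: step 7

Remark: target ring numbering is C1 = C(OH)(CH2OBz), C2 and C3 = CH(OAc), C4=C5, C6 = CH(OH); pyranoid and lactone intermediates carry carbohydrate numbering; compound 1 and all reagents are taken as commercial, and the enol-ether intermediates 4–8 are kept away from acid (Et3N-deactivated silica).

Step 1
Reactants: 1 2,3-O-isopropylidene-D-ribono-1,4-lactone
Product: 2 5-aldehydo-2,3-O-isopropylidene-D-ribono-1,4-lactone (C5 alcohol of 1 oxidised to CHO)
Conditions: Dess–Martin periodinane, NaHCO3, CH2Cl2, 0 °C to rt; used crude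
Reagents that add atoms: none
Why: Dess–Martin oxidation of the only free (primary) hydroxyl should stop at the aldehyde under buffered, non-basic conditions that leave C4 and the lactone untouched.

Step 2
Reactants: 2 5-aldehydo-2,3-O-isopropylidene-D-ribono-1,4-lactone
Product: 3 5,6-dideoxy-2,3-O-isopropylidene-6-(4,4,5,5-tetramethyl-1,3,2-dioxaborolan-2-yl)-D-ribo-hex-5-(E)-enono-1,4-lactone
Conditions: Cl2CHBpin, CrCl2, LiI, THF, rt
Reagents that add atoms: 2-(dichloromethyl)-4,4,5,5-tetramethyl-1,3,2-dioxaborolane, ClC(Cl)B1OC(C)(C)C(C)(C)O1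
Why: Takai–Utimoto boryl-olefination through a gem-dichromium reagent is aldehyde-selective and non-basic, and should give the (E)-alkenyl boronate.

Step 3
Reactants: 3 (E)-alkenyl pinacol boronate lactone
Product: 4 5-deoxy-2,3-O-isopropylidene-6-O-(4-methoxybenzyl)-D-ribo-hex-5-(E)-enono-1,4-lactone
Conditions: Cu(OAc)2 (2 equiv), Et3N (4 equiv), 4-methoxybenzyl alcohol (excess), CH2Cl2, 4 Å sieves, air, rt
Reagents that add atoms: 4-methoxybenzyl alcohol, COc1ccc(CO)cc1
Why: Copper-promoted oxidative C–O coupling of an alkenyl boronate with an alcohol (Chan–Lam type enol ether synthesis) should proceed with retention of the (E)-geometry and, at room temperature, without opening the lactone.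

Step 4
Reactants: 4 (E)-enol ether lactone
Product: 5 1,6-dideoxy-1-(dimethyloxosulfuranylidene)-3,4-O-isopropylidene-7-O-(4-methoxybenzyl)-D-ribo-hept-6-(E)-en-2-ulose (β-keto sulfoxonium ylide with free 5-OH)
Conditions: Me3S(O)I, KOtBu, THF, reflux; then 4, 0 °C to rt
Reagents that add atoms: trimethylsulfoxonium iodide, C[S+](C)(C)=O.[I-]
Why: Acylation of dimethylsulfoxonium methylide (Corey–Chaykovsky ylide) by the lactone carbonyl should open the ring to the stabilised β-keto ylide and free the C5 hydroxyl without touching a stereocentre.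

Step 5
Reactants: 5 β-keto sulfoxonium ylide
Product: 6 1,5-anhydro-6-deoxy-3,4-O-isopropylidene-7-O-(4-methoxybenzyl)-D-ribo-hept-6-(E)-en-2-ulose (a tetrahydropyran-3-one)
Conditions: [Ir(cod)Cl]2 (2.5 mol %), 1,2-dichloroethane, 70 °C, slow addition
Reagents that add atoms: none
Why: Iridium-carbene formation with loss of DMSO and intramolecular O–H insertion of the C5 hydroxyl should close the six-membered ether (a one-carbon ring expansion of the lactone), O–H insertion being expected to outrun carbene addition to the distal enol ether.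

Step 6
Reactants: 6 tetrahydropyran-3-one
Product: 8 1,5-anhydro-2-O-benzoyl-6-deoxy-3,4-O-isopropylidene-7-O-(4-methoxybenzyl)-D-ribo-hepta-1,6(E)-dienitol, via potassium enolate 7 (not isolated)
Conditions: KN(SiMe3)2, THF, −78 °C; then Bz2O, −78 to 0 °C
Reagents that add atoms: benzoic anhydride, O=C(OC(=O)c1ccccc1)c1ccccc1
Why: Kinetic deprotonation at the unhindered O–CH2 α-carbon (the other α-carbon is the ring-fusion methine of the acetonide) and O-acylation of the potassium enolate should give the enol benzoate.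

Step 7
Reactants: 8 2-O-benzoyl glycal with (E)-enol ether side chain
Product: 9 1-O-benzoyl-1-C-formyl-2,3-O-isopropylidene-6-O-(4-methoxybenzyl)cyclohex-4-ene-1,2,3,6-tetrol (target numbering; CHO, 2-O, 3-O and 6-OPMB on one face, 1-OBz on the other)
Conditions: 1,2-dichlorobenzene (0.02 M), 2,6-di-tert-butyl-4-methylpyridine (0.2 equiv), base-washed sealed tube, 190 °C
Reagents that add atoms: none
Why: A concerted thermal [3,3]-sigmatropic (Claisen) shift of the allyl vinyl ether array C2=C1–O5–C5–C6=C7 of 8 forms the C2–C7 bond as C5–O5 breaks, so O5 leaves the ring as the formyl oxygen. The closest known reaction is the carbocyclic Claisen ring contraction of 2-alkenyl-3,4-dihydro-2H-pyrans, established for 5-vinyl glycals that give cyclohexenecarbaldehydes; here both bond-forming termini carry oxygen donors (OBz on C2, OPMB on C7), which should lower the barrier. The carbocycle C2–C3–C4–C5–C6–C7 is closed by joining its two ends C2 and C7 through a bicyclo[2.2.2]-like boat transition state, the only geometry the two-atom C3–C4 tether (held near-eclipsed by the cis-fused acetonide) allows. The quaternary centre (target C1) is set by suprafacial transfer from C5: C7 reaches the enol benzoate on the face where C5 holds the side chain, anti to the acetonide, so CHO ends cis and OBz trans to the acetonide oxygens. The C6 centre is set by the (E)-enol ether geometry, because in the enforced boat the outside substituent of C7 ends cis to the formyl group, and the new C4=C5 alkene is necessarily cis in the ring. The selectivity needed is the concerted shift over ionisation of the doubly allylic C5–O5 bond (which would scramble C6); a non-polar medium, an acid scavenger and the acetal-locked 3,4-oxygens (no competing [3,3] array) should secure it.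

Step 8
Reactants: 9 α-benzoyloxy cyclohexenecarbaldehyde
Product: 11 1-C-(benzoyloxymethyl)-2,3-O-isopropylidene-6-O-(4-methoxybenzyl)cyclohex-4-ene-1,2,3,6-tetrol (free tertiary 1-OH), via primary alcohol 10 (not isolated)
Conditions: NaBH4, THF/MeOH, −20 to 0 °C; then Et3N (cat.), MeOH, rt
Reagents that add atoms: none
Why: Borohydride reduction of the aldehyde gives a primary alcohol next to the tertiary benzoate, and the 1,2 O-to-O acyl migration through a five-membered orthoester should deliver the benzoyl group to the primary oxygen (the only shift possible, since C2/C3 are an acetonide and C6 a PMB ether).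

Step 9
Reactants: 11 acetonide with primary benzoate
Product: 12 1-C-(benzoyloxymethyl)-6-O-(4-methoxybenzyl)cyclohex-4-ene-1,2,3,6-tetrol (1,2,3-triol)
Conditions: AcOH/H2O 4:1, 45 °C
Reagents that add atoms: none
Why: Mild acid hydrolysis of the cis-fused isopropylidene acetal should free the C2/C3 diol while the PMB ether and the benzoate survive.

Step 10
Reactants: 12 triol
Product: 13 2,3-di-O-acetyl-1-C-(benzoyloxymethyl)-6-O-(4-methoxybenzyl)cyclohex-4-ene-1,2,3,6-tetrol
Conditions: Ac2O, pyridine, 0 °C to rt (no DMAP)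
Reagents that add atoms: acetic anhydride, CC(=O)OC(C)=O
Why: Standard acetylation should esterify the two secondary hydroxyls while the flanked tertiary C1 hydroxyl stays free under DMAP-free conditions.

Step 11
Reactants: 13 diacetate PMB ether
Product: 14 [(1R,2R,3R,6S)-2,3-bis(acetyloxy)-1,6-dihydroxycyclohex-4-en-1-yl]methyl benzoate (CNP0130780.2)
Conditions: DDQ, CH2Cl2/pH 7 phosphate buffer, 0 °C to rt
Reagents that add atoms: none
Why: Oxidative PMB cleavage (hydride abstraction to the oxocarbenium ion, then hydrolysis) should release the C6 hydroxyl under neutral conditions that cause no acyl migration.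

**Compound list**

1 | 2,3-O-isopropylidene-D-ribono-1,4-lactone | O=C1[C@@H]2OC(C)(C)O[C@@H]2[C@@H](CO)O1 | starting material
2 | 5-aldehydo-2,3-O-isopropylidene-D-ribono-1,4-lactone | O=C1[C@@H]2OC(C)(C)O[C@@H]2[C@@H](C=O)O1 | intermediate
3 | 5,6-dideoxy-2,3-O-isopropylidene-6-(pinacolboryl)-D-ribo-hex-5-(E)-enono-1,4-lactone | O=C1[C@@H]2OC(C)(C)O[C@@H]2[C@@H](/C=C/B3OC(C)(C)C(C)(C)O3)O1 | intermediate
4 | 5-deoxy-2,3-O-isopropylidene-6-O-(4-methoxybenzyl)-D-ribo-hex-5-(E)-enono-1,4-lactone | O=C1[C@@H]2OC(C)(C)O[C@@H]2[C@@H](/C=C/OCc3ccc(OC)cc3)O1 | intermediate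
5 | 1,6-dideoxy-1-(dimethyloxosulfuranylidene)-3,4-O-isopropylidene-7-O-(4-methoxybenzyl)-D-ribo-hept-6-(E)-en-2-ulose | CS(C)(=O)=CC(=O)[C@@H]1OC(C)(C)O[C@@H]1[C@H](O)/C=C/OCc1ccc(OC)cc1 | intermediate
6 | 1,5-anhydro-6-deoxy-3,4-O-isopropylidene-7-O-(4-methoxybenzyl)-D-ribo-hept-6-(E)-en-2-ulose | O=C1CO[C@H](/C=C/OCc2ccc(OC)cc2)[C@H]2OC(C)(C)O[C@@H]12 | intermediate
7 | potassium 1,2-enolate of 6 | [K+].[O-]C1=CO[C@H](/C=C/OCc2ccc(OC)cc2)[C@H]2OC(C)(C)O[C@@H]12 | intermediate
8 | 1,5-anhydro-2-O-benzoyl-6-deoxy-3,4-O-isopropylidene-7-O-(4-methoxybenzyl)-D-ribo-hepta-1,6(E)-dienitol | O=C(OC1=CO[C@H](/C=C/OCc2ccc(OC)cc2)[C@H]2OC(C)(C)O[C@@H]12)c1ccccc1 | intermediate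
9 | 1-O-benzoyl-1-C-formyl-2,3-O-isopropylidene-6-O-(4-methoxybenzyl)cyclohex-4-ene-1,2,3,6-tetrol (CHO, 2-O, 3-O, 6-O cis; 1-OBz trans) | O=C[C@@]1(OC(=O)c2ccccc2)[C@@H](OCc2ccc(OC)cc2)C=C[C@H]2OC(C)(C)O[C@@H]12 | intermediate
10 | 1-O-benzoyl-1-C-(hydroxymethyl)-2,3-O-isopropylidene-6-O-(4-methoxybenzyl)cyclohex-4-ene-1,2,3,6-tetrol | OC[C@@]1(OC(=O)c2ccccc2)[C@@H](OCc2ccc(OC)cc2)C=C[C@H]2OC(C)(C)O[C@@H]12 | intermediate
11 | 1-C-(benzoyloxymethyl)-2,3-O-isopropylidene-6-O-(4-methoxybenzyl)cyclohex-4-ene-1,2,3,6-tetrol | O=C(OC[C@@]1(O)[C@@H](OCc2ccc(OC)cc2)C=C[C@H]2OC(C)(C)O[C@@H]12)c1ccccc1 | intermediate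
12 | 1-C-(benzoyloxymethyl)-6-O-(4-methoxybenzyl)cyclohex-4-ene-1,2,3,6-tetrol | O=C(OC[C@@]1(O)[C@@H](OCc2ccc(OC)cc2)C=C[C@@H](O)[C@H]1O)c1ccccc1 | intermediate
13 | 2,3-di-O-acetyl-1-C-(benzoyloxymethyl)-6-O-(4-methoxybenzyl)cyclohex-4-ene-1,2,3,6-tetrol | O=C(OC[C@@]1(O)[C@@H](OCc2ccc(OC)cc2)C=C[C@@H](OC(C)=O)[C@H]1OC(C)=O)c1ccccc1 | intermediate
14 | [(1R,2R,3R,6S)-2,3-bis(acetyloxy)-1,6-dihydroxycyclohex-4-en-1-yl]methyl benzoate | CC(=O)O[C@@H]1[C@H](OC(C)=O)C=C[C@H](O)[C@]1(O)COC(=O)c1ccccc1 | target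

**Step count.** Total steps: 11. Longest linear sequence: 11 (fully linear from 1).

**Steps most likely to fail**

Step 7 (key step). The boat-shaped [3,3] shift may be outrun by heterolysis of the doubly activated allylic C5–O5 bond, giving an ion pair that recombines without control at C6 or degrades at the temperature required. The fallback closes the ring by olefin metathesis instead; it sets out from 1 and comes back at 11.
- Iodination of 1 (I2, PPh3, imidazole) would give 5-deoxy-5-iodo-2,3-O-isopropylidene-D-ribono-1,4-lactone F1.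
- Zinc dust in THF/water should open it by reductive β-elimination of the carboxylate (Bernet–Vasella type) to 4,5-dideoxy-2,3-O-isopropylidene-D-erythro-pent-4-enonic acid F2.
- Esterification (Me3SiCHN2, MeOH) gives the methyl ester F3, and acylation of dimethylsulfoxonium methylide the β-keto sulfoxonium ylide F4.
- O–H insertion with benzoic acid catalysed by [Ir(cod)Cl]2 gives the benzoyloxymethyl ketone F5.
- Chelation-controlled, syn-selective addition of the (Z)-γ-(4-methoxybenzyloxy)allyl aluminium reagent (allyl 4-methoxybenzyl ether, sec-BuLi, then Et2AlCl) should give the 1,7-diene F6.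
- Ring-closing metathesis with the second-generation Grubbs catalyst closes C4=C5 to give 11.
- The price is that C1 and C6 are then set in an acyclic carbonyl addition.

Step 5. The iridium carbene may add to the electron-rich enol ether (cyclopropanation) instead of inserting into the O–H bond. The fallback expands the ring before the enol ether exists; it sets out from 1 and comes back at 6.
- Silylation of 1 (TBSCl, imidazole) gives the 5-O-silyl lactone F7.
- The sulfoxonium ylide opens it to the hydroxy keto ylide F8.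
- O–H insertion with [Ir(cod)Cl]2, now without a competing alkene, gives the silyloxymethyl pyranone F9.
- HF·pyridine frees the alcohol F10, and Dess–Martin oxidation gives the aldehyde F11.
- Boryl-olefination (Cl2CHBpin, CrCl2, LiI) gives the (E)-alkenyl boronate F12.
- Etherification with 4-methoxybenzyl alcohol and Cu(OAc)2 gives 6.

Step 6. Deprotonation may occur on the acetonide-bearing side with β-elimination of the C4 oxygen, or the enolate may be acylated on carbon. The fallback uses soft enolisation and carries silicon, not benzoyl, through the rearrangement; it sets out from 6 and comes back at 12.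
- Et3SiOTf and Et3N convert 6 into the 2-O-triethylsilyl glycal F13.
- The same thermal Claisen shift gives the α-silyloxy aldehyde F14.
- NaBH4 gives the primary alcohol F15.
- BzCl in pyridine gives the primary benzoate F16.
- The acid treatment of step 9 (AcOH/H2O/THF, 45 °C) removes the tertiary silyl ether together with the acetonide and gives 12.

Further compounds
F1 | step 7 | 5-deoxy-5-iodo-2,3-O-isopropylidene-D-ribono-1,4-lactone | O=C1[C@@H]2OC(C)(C)O[C@@H]2[C@@H](CI)O1
F2 | step 7 | 4,5-dideoxy-2,3-O-isopropylidene-D-erythro-pent-4-enonic acid | OC(=O)[C@@H]1OC(C)(C)O[C@@H]1C=C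
F3 | step 7 | methyl 4,5-dideoxy-2,3-O-isopropylidene-D-erythro-pent-4-enonate | COC(=O)[C@@H]1OC(C)(C)O[C@@H]1C=C
F4 | step 7 | 1,5,6-trideoxy-1-(dimethyloxosulfuranylidene)-3,4-O-isopropylidene-D-erythro-hex-5-en-2-ulose | CS(C)(=O)=CC(=O)[C@@H]1OC(C)(C)O[C@@H]1C=C
F5 | step 7 | 1-O-benzoyl-5,6-dideoxy-3,4-O-isopropylidene-D-erythro-hex-5-en-2-ulose | O=C(OCC(=O)[C@@H]1OC(C)(C)O[C@@H]1C=C)c1ccccc1
F6 | step 7 | open-chain 1,7-diene corresponding to 11 with C4=C5 replaced by two vinyl groups | O=C(OC[C@@](O)([C@@H](OCc1ccc(OC)cc1)C=C)[C@@H]1OC(C)(C)O[C@@H]1C=C)c1ccccc1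
F7 | step 5 | 5-O-(tert-butyldimethylsilyl)-2,3-O-isopropylidene-D-ribono-1,4-lactone | O=C1[C@@H]2OC(C)(C)O[C@@H]2[C@@H](CO[Si](C)(C)C(C)(C)C)O1
F8 | step 5 | 6-O-(tert-butyldimethylsilyl)-1-deoxy-1-(dimethyloxosulfuranylidene)-3,4-O-isopropylidene-D-psicose | CS(C)(=O)=CC(=O)[C@@H]1OC(C)(C)O[C@@H]1[C@H](O)CO[Si](C)(C)C(C)(C)C
F9 | step 5 | 1,5-anhydro-6-O-(tert-butyldimethylsilyl)-3,4-O-isopropylidene-D-psicose | O=C1CO[C@H](CO[Si](C)(C)C(C)(C)C)[C@H]2OC(C)(C)O[C@@H]12
F10 | step 5 | 1,5-anhydro-3,4-O-isopropylidene-D-psicose | O=C1CO[C@H](CO)[C@H]2OC(C)(C)O[C@@H]12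
F11 | step 5 | 6-aldehydo-1,5-anhydro-3,4-O-isopropylidene-D-psicose | O=C1CO[C@H](C=O)[C@H]2OC(C)(C)O[C@@H]12
F12 | step 5 | 1,5-anhydro-6,7-dideoxy-3,4-O-isopropylidene-7-(pinacolboryl)-D-ribo-hept-6-(E)-en-2-ulose | O=C1CO[C@H](/C=C/B2OC(C)(C)C(C)(C)O2)[C@H]2OC(C)(C)O[C@@H]12
F13 | step 6 | 1,5-anhydro-6-deoxy-3,4-O-isopropylidene-7-O-(4-methoxybenzyl)-2-O-(triethylsilyl)-D-ribo-hepta-1,6(E)-dienitol | CC[Si](CC)(CC)OC1=CO[C@H](/C=C/OCc2ccc(OC)cc2)[C@H]2OC(C)(C)O[C@@H]12
F14 | step 6 | 1-C-formyl-2,3-O-isopropylidene-6-O-(4-methoxybenzyl)-1-O-(triethylsilyl)cyclohex-4-ene-1,2,3,6-tetrol | O=C[C@@]1(O[Si](CC)(CC)CC)[C@@H](OCc2ccc(OC)cc2)C=C[C@H]2OC(C)(C)O[C@@H]12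
F15 | step 6 | 1-C-(hydroxymethyl)-2,3-O-isopropylidene-6-O-(4-methoxybenzyl)-1-O-(triethylsilyl)cyclohex-4-ene-1,2,3,6-tetrol | OC[C@@]1(O[Si](CC)(CC)CC)[C@@H](OCc2ccc(OC)cc2)C=C[C@H]2OC(C)(C)O[C@@H]12
F16 | step 6 | 1-C-(benzoyloxymethyl)-2,3-O-isopropylidene-6-O-(4-methoxybenzyl)-1-O-(triethylsilyl)cyclohex-4-ene-1,2,3,6-tetrol | O=C(OC[C@@]1(O[Si](CC)(CC)CC)[C@@H](OCc2ccc(OC)cc2)C=C[C@H]2OC(C)(C)O[C@@H]12)c1ccccc1
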